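**Plan**

- Retrosynthesis: once the ring-A bromine (ortho to OH) and the MOM/dioxolane masks are removed, the two adjacent ring-A bonds C–OH and C–C(=O) are cut together. This gives 3-methoxy-5-methylbenzyne and the ring-B carboxylate. The cut is possible because the ring-A ketone carbon lies between the OMe carbon and the OH carbon, the pattern a 3-methoxyaryne takes up from a carboxylate.
- Ring B is cut further at C6′–CH2 (prenyl, Stille) and C2′–CHO (Vilsmeier–Haack), back to methyl 3,5-dihydroxybenzoate. The aryne precursor comes from 3-methoxy-5-methylphenol by carbamate-directed silylation.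
- Forward: both benzene rings are bought and no ring is formed. Ring B is formylated, brominated, protected and prenylated and its acid freed (steps 1–6); the silyl triflate is made (steps 7–9); the halves are joined in step 10; ring A is then brominated and all masks are removed.
- Stereochemistry: none has to be set. The target has no stereocentre and the prenyl double bond carries two identical methyl groups.

Key step: step 10

Remark: acid 9 carries an acid-labile acetal next to the carboxyl group, so it is assumed to be isolated cold at pH 4 and converted into its cesium salt without storage.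

**Route**

Step 1
Reactants: 1 methyl 3,5-dihydroxybenzoate
Product: 3 methyl 2-formyl-3,5-dihydroxybenzoate, via aryl iminium salt 2 (not isolated)
Conditions: POCl3, DMF, MeCN, 0 °C → rt; then H2O, 50 °C
Reagents that add atoms: N,N-dimethylformamide, CN(C)C=O; water, O
Why: Vilsmeier–Haack formylation of the resorcinol ring should occur para to one hydroxyl and ortho to the other (next to the ester) and not at the more crowded carbon between the two hydroxyls, as is usual for 5-substituted resorcinols, and the ester tolerates the chloroiminium reagent.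

Step 2
Reactants: 3 methyl 2-formyl-3,5-dihydroxybenzoate
Product: 4 methyl 2-bromo-6-formyl-3,5-dihydroxybenzoate
Conditions: NBS (1.0 equiv), MeCN, −20 → 0 °C
Reagents that add atoms: N-bromosuccinimide, O=C1CCC(=O)N1Br
Why: Electrophilic aromatic bromination of this 2,4-dihydroxybenzaldehyde-type ring should go to the carbon para to the chelated hydroxyl and ortho to the free one (the usual 5-position of 2,4-dihydroxybenzaldehydes), here the carbon beside the ester, and one equivalent at low temperature limits a second bromination between the hydroxyls.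

Step 3
Reactants: 4 methyl 2-bromo-6-formyl-3,5-dihydroxybenzoate
Product: 5 methyl 2-bromo-6-formyl-3,5-bis(methoxymethoxy)benzoate
Conditions: MOMCl, i-Pr2NEt, CH2Cl2, 0 °C → rt
Reagents that add atoms: chloromethyl methyl ether, COCCl
Why: Williamson-type O-alkylation of both phenols with MOMCl and a hindered amine base gives ethers that are stable to base, fluoride and organometallic reagents and can later be removed together with the acetal.

Step 4
Reactants: 5 methyl 2-bromo-6-formyl-3,5-bis(methoxymethoxy)benzoate
Product: 6 methyl 2-bromo-6-(1,3-dioxolan-2-yl)-3,5-bis(methoxymethoxy)benzoate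
Conditions: TMSOCH2CH2OTMS, TMSOTf (cat.), CH2Cl2, −78 → −20 °C; pyridine quench
Reagents that add atoms: 1,2-bis(trimethylsilyloxy)ethane, C[Si](C)(C)OCCO[Si](C)(C)C
Why: Silyl-triflate-catalysed acetalisation with the bis-silyl ether of ethylene glycol forms the dioxolane under aprotic conditions at low temperature, where the aryl MOM ethers (which need stoichiometric silyl triflate at higher temperature to cleave) and the neighbouring ester should stay intact.

Step 5
Reactants: 6 methyl 2-bromo-6-(1,3-dioxolan-2-yl)-3,5-bis(methoxymethoxy)benzoate; 7 tributyl(3-methylbut-2-en-1-yl)stannane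
Product: 8 methyl 2-(1,3-dioxolan-2-yl)-3,5-bis(methoxymethoxy)-6-(3-methylbut-2-en-1-yl)benzoate
Conditions: Pd(PPh3)4 (cat.), DMF, 100 °C
Reagents that add atoms: none
Why: Stille cross-coupling with zerovalent palladium should join the aryl bromide, activated by the ortho ester, to the unsubstituted CH2 terminus of the allyl unit because reductive elimination at the gem-dimethyl terminus is sterically disfavoured, and the neutral conditions spare the acetal and MOM groups.

Step 6
Reactants: 8 methyl 2-(1,3-dioxolan-2-yl)-3,5-bis(methoxymethoxy)-6-(3-methylbut-2-en-1-yl)benzoate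
Product: 9 2-(1,3-dioxolan-2-yl)-3,5-bis(methoxymethoxy)-6-(3-methylbut-2-en-1-yl)benzoic acid
Conditions: NaSEt, DMF, 80 °C; then cold 0.5 M HCl to pH 4, extract at once
Reagents that add atoms: none
Why: The ester flanked by two ortho carbon substituents resists attack at the carbonyl, so it is cleaved by SN2 demethylation with thiolate at the O-methyl carbon, which leaves the MOM ethers, the dioxolane and the prenyl group alone, and the brief cold acidification limits acetal loss assisted by the neighbouring acid.

Step 7
Reactants: 10 3-methoxy-5-methylphenol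
Product: 11 3-methoxy-5-methylphenyl N-isopropylcarbamate
Conditions: i-PrNCO, Et3N (cat.), CH2Cl2, rt
Reagents that add atoms: isopropyl isocyanate, CC(C)N=C=O
Why: Base-catalysed addition of the phenol to the isocyanate gives a secondary carbamate, a strong ortho-directing group that can later be removed under mild amine conditions.

Step 8
Reactants: 11 3-methoxy-5-methylphenyl N-isopropylcarbamate
Product: 15 3-methoxy-5-methyl-2-(trimethylsilyl)phenyl N-isopropylcarbamate, via N-silyl carbamate 12 (not isolated), via aryllithium 13 (not isolated), via N,C-bis-silyl carbamate 14 (not isolated)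
Conditions: TMSOTf, TMEDA, Et2O, 0 °C → rt; then TMEDA, n-BuLi, −78 °C; TMSCl, −78 °C → rt; aq. NaHSO4
Reagents that add atoms: chlorotrimethylsilane, C[Si](C)(C)Cl
Why: Directed ortho-metalation after in-situ N-silylation of the N–H should remove the ring proton between the carbamate oxygen and the methoxyl (the doubly activated site), the aryllithium is trapped by TMSCl, and the aqueous acid work-up frees the N–H again.

Step 9
Reactants: 15 3-methoxy-5-methyl-2-(trimethylsilyl)phenyl N-isopropylcarbamate
Product: 17 3-methoxy-5-methyl-2-(trimethylsilyl)phenyl trifluoromethanesulfonate, via silyl phenol 16 (not isolated)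
Conditions: DBU, Et2NH, MeCN, 40 °C; then PhNTf2, rt
Reagents that add atoms: N-phenylbis(trifluoromethanesulfonimide), O=S(=O)(N(c1ccccc1)S(=O)(=O)C(F)(F)F)C(F)(F)F
Why: DBU-induced E1cB cleavage of the secondary carbamate (the isocyanate being scavenged by Et2NH) liberates the hindered phenoxide, which is sulfonylated in the same flask by PhNTf2 to give the ortho-silylaryl triflate.

Step 10
Reactants: 9 2-(1,3-dioxolan-2-yl)-3,5-bis(methoxymethoxy)-6-(3-methylbut-2-en-1-yl)benzoic acid; 17 3-methoxy-5-methyl-2-(trimethylsilyl)phenyl trifluoromethanesulfonate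
Product: 21 (2-hydroxy-6-methoxy-4-methylphenyl)[2-(1,3-dioxolan-2-yl)-3,5-bis(methoxymethoxy)-6-(3-methylbut-2-en-1-yl)phenyl]methanone, via cesium carboxylate 18 (not isolated), via 3-methoxy-5-methylbenzyne 19 (not isolated), via 2-cesioaryl ester 20 (not isolated)
Conditions: Cs2CO3 (0.5 equiv), MeOH, rt, evaporate and dry (toluene azeotrope, vacuum); then 17 (1.3 equiv), CsF (3 equiv), THF, 125 °C, sealed tube; AcOH quench
Reagents that add atoms: none
Why: Fluoride removes the silyl group of 17 and triflate departs, giving aryne 19; the oxygen of carboxylate 18 adds to the aryne carbon remote from the methoxyl, and the aryl anion 20 so formed, flanked by OMe and the ester oxygen, attacks its own ester carbonyl through a four-membered transition state, the tetrahedral intermediate then opening to the chelated phenoxide ketone (a net 1,3 O-to-C acyl shift of the anionic Fries type). The closest known reaction type is the fluoride-mediated insertion of arynes into the C(=O)–O bond of carboxylic acids to give ortho-hydroxyaryl ketones, which is known to place the acyl group next to the methoxyl of 3-methoxybenzyne. No ring is closed (the four-membered array is only a transition structure) and no stereocentre is formed. Regioselectivity is needed and comes from the methoxyl beside the triple bond, whose inductive pull distorts the aryne so that the nucleophile enters at the distal carbon and the negative charge develops next to OMe. Acyl transfer must outrun protonation of 20, which the preformed, dried cesium salt in THF free of O–H and N–H donors is meant to secure, and the crowded ketone is thus made intramolecularly after an unhindered O-arylation. The MOM and dioxolane masks keep phenoxide arylation and attack on the aldehyde out of play, and only a small excess of 17 is used so that the product phenoxide is not arylated.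

Step 11
Reactants: 21 (2-hydroxy-6-methoxy-4-methylphenyl)[2-(1,3-dioxolan-2-yl)-3,5-bis(methoxymethoxy)-6-(3-methylbut-2-en-1-yl)phenyl]methanone
Product: 22 (3-bromo-2-hydroxy-6-methoxy-4-methylphenyl)[2-(1,3-dioxolan-2-yl)-3,5-bis(methoxymethoxy)-6-(3-methylbut-2-en-1-yl)phenyl]methanone
Conditions: NBS (1.0 equiv), i-Pr2NH (10 mol %), CH2Cl2, −78 → −20 °C, dark
Reagents that add atoms: N-bromosuccinimide, O=C1CCC(=O)N1Br
Why: Amine-catalysed electrophilic bromination with NBS should deliver bromine ortho to the free phenol through the hydrogen-bonded N-bromoamine, at the ring-A carbon para to the methoxyl, and at low temperature the highly activated phenol ring is expected to react before the prenyl double bond or the ketone-deactivated ring B.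

Step 12
Reactants: 22 (3-bromo-2-hydroxy-6-methoxy-4-methylphenyl)[2-(1,3-dioxolan-2-yl)-3,5-bis(methoxymethoxy)-6-(3-methylbut-2-en-1-yl)phenyl]methanone
Product: 23 Pestalone B, 2-(3-bromo-2-hydroxy-6-methoxy-4-methylbenzoyl)-4,6-dihydroxy-3-(3-methylbut-2-en-1-yl)benzaldehyde
Conditions: 2 M aq. HCl, THF, 40 °C
Reagents that add atoms: water, O
Why: Acid-catalysed hydrolysis of the two MOM acetals and the dioxolane, all activated by ortho or para carbonyl groups, should proceed in dilute aqueous acid that is mild enough to leave the prenyl double bond, the aryl bromide and the methyl ether untouched.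

**Compound list**

1 | methyl 3,5-dihydroxybenzoate | COC(=O)c1cc(O)cc(O)c1 | starting material
2 | [2,4-dihydroxy-6-(methoxycarbonyl)benzylidene]dimethyliminium dichlorophosphate | COC(=O)c1cc(O)cc(O)c1C=[N+](C)C.[O-]P(=O)(Cl)Cl | intermediate (not isolated)
3 | methyl 2-formyl-3,5-dihydroxybenzoate | COC(=O)c1cc(O)cc(O)c1C=O | intermediate
4 | methyl 2-bromo-6-formyl-3,5-dihydroxybenzoate | COC(=O)c1c(Br)c(O)cc(O)c1C=O | intermediate
5 | methyl 2-bromo-6-formyl-3,5-bis(methoxymethoxy)benzoate | COC(=O)c1c(Br)c(OCOC)cc(OCOC)c1C=O | intermediate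
6 | methyl 2-bromo-6-(1,3-dioxolan-2-yl)-3,5-bis(methoxymethoxy)benzoate | COC(=O)c1c(Br)c(OCOC)cc(OCOC)c1C2OCCO2 | intermediate
7 | tributyl(3-methylbut-2-en-1-yl)stannane | CCCC[Sn](CCCC)(CCCC)CC=C(C)C | starting material
8 | methyl 2-(1,3-dioxolan-2-yl)-3,5-bis(methoxymethoxy)-6-(3-methylbut-2-en-1-yl)benzoate | COC(=O)c1c(CC=C(C)C)c(OCOC)cc(OCOC)c1C2OCCO2 | intermediate
9 | 2-(1,3-dioxolan-2-yl)-3,5-bis(methoxymethoxy)-6-(3-methylbut-2-en-1-yl)benzoic acid | OC(=O)c1c(CC=C(C)C)c(OCOC)cc(OCOC)c1C2OCCO2 | intermediate
10 | 3-methoxy-5-methylphenol | COc1cc(C)cc(O)c1 | starting material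
11 | 3-methoxy-5-methylphenyl N-isopropylcarbamate | COc1cc(C)cc(OC(=O)NC(C)C)c1 | intermediate
12 | 3-methoxy-5-methylphenyl N-isopropyl-N-(trimethylsilyl)carbamate | COc1cc(C)cc(OC(=O)N(C(C)C)[Si](C)(C)C)c1 | intermediate (not isolated)
13 | 2-lithio-3-methoxy-5-methylphenyl N-isopropyl-N-(trimethylsilyl)carbamate | COc1cc(C)cc(OC(=O)N(C(C)C)[Si](C)(C)C)c1[Li] | intermediate (not isolated)
14 | 3-methoxy-5-methyl-2-(trimethylsilyl)phenyl N-isopropyl-N-(trimethylsilyl)carbamate | COc1cc(C)cc(OC(=O)N(C(C)C)[Si](C)(C)C)c1[Si](C)(C)C | intermediate (not isolated)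
15 | 3-methoxy-5-methyl-2-(trimethylsilyl)phenyl N-isopropylcarbamate | COc1cc(C)cc(OC(=O)NC(C)C)c1[Si](C)(C)C | intermediate
16 | 3-methoxy-5-methyl-2-(trimethylsilyl)phenol (present as its DBU salt) | COc1cc(C)cc(O)c1[Si](C)(C)C | intermediate (not isolated)
17 | 3-methoxy-5-methyl-2-(trimethylsilyl)phenyl trifluoromethanesulfonate | COc1cc(C)cc(OS(=O)(=O)C(F)(F)F)c1[Si](C)(C)C | intermediate
18 | cesium 2-(1,3-dioxolan-2-yl)-3,5-bis(methoxymethoxy)-6-(3-methylbut-2-en-1-yl)benzoate | [Cs+].[O-]C(=O)c1c(CC=C(C)C)c(OCOC)cc(OCOC)c1C2OCCO2 | intermediate (not isolated)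
19 | 3-methoxy-5-methylbenzyne | COC1=CC(C)=CC#C1 | intermediate (not isolated)
20 | 2-cesio-3-methoxy-5-methylphenyl 2-(1,3-dioxolan-2-yl)-3,5-bis(methoxymethoxy)-6-(3-methylbut-2-en-1-yl)benzoate | COc1cc(C)cc(OC(=O)c2c(CC=C(C)C)c(OCOC)cc(OCOC)c2C3OCCO3)c1[Cs] | intermediate (not isolated)
21 | (2-hydroxy-6-methoxy-4-methylphenyl)[2-(1,3-dioxolan-2-yl)-3,5-bis(methoxymethoxy)-6-(3-methylbut-2-en-1-yl)phenyl]methanone | COc1cc(C)cc(O)c1C(=O)c1c(C2OCCO2)c(OCOC)cc(OCOC)c1CC=C(C)C | intermediate
22 | (3-bromo-2-hydroxy-6-methoxy-4-methylphenyl)[2-(1,3-dioxolan-2-yl)-3,5-bis(methoxymethoxy)-6-(3-methylbut-2-en-1-yl)phenyl]methanone | COc1cc(C)c(Br)c(O)c1C(=O)c1c(C2OCCO2)c(OCOC)cc(OCOC)c1CC=C(C)C | intermediate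
23 | Pestalone B, 2-(3-bromo-2-hydroxy-6-methoxy-4-methylbenzoyl)-4,6-dihydroxy-3-(3-methylbut-2-en-1-yl)benzaldehyde | COc1cc(C)c(Br)c(O)c1C(=O)c1c(C=O)c(O)cc(O)c1CC=C(C)C | target

**Step count and risks**

Total steps: 12. Longest linear sequence: 9 steps (steps 1–6, then 10–12); the three-step branch 7–9 joins at step 10.

Steps most likely to fail:

1. Step 10. The aryl anion formed after O-arylation may be protonated, or its 1,3-shift onto a carbonyl shielded by two ortho substituents may be too slow, so that the reaction stops at the aryl ester stage.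
   Fallback: it sets out from ester 8 and carbamate 11 and returns at 21; the ketone is made by adding a ring-A aryllithium to a ring-B aldehyde and oxidising. Ester 8 is reduced with LiAlH4 (THF, 0 °C) to [2-(1,3-dioxolan-2-yl)-3,5-bis(methoxymethoxy)-6-(3-methylbut-2-en-1-yl)phenyl]methanol F1. Dess–Martin periodinane (NaHCO3, CH2Cl2) oxidises this to 2-(1,3-dioxolan-2-yl)-3,5-bis(methoxymethoxy)-6-(3-methylbut-2-en-1-yl)benzaldehyde F2. Aryllithium 13, generated from 11 as in step 8, is added to F2 at −78 °C, and a pH 7 work-up (which also frees the N–H) should give the racemic diaryl carbinol carbamate F3. A second Dess–Martin oxidation gives the diaryl ketone carbamate F4, and DBU/Et2NH in MeCN at 40 °C removes the carbamate to give 21.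

2. Step 11. The electrophilic bromine may attack the electron-rich trisubstituted side-chain double bond (with capture by the neighbouring MOM oxygen) in competition with ring bromination.
   Fallback: it sets out from bromide 6 and returns at 22; the side chain is carried as a much less nucleophilic monosubstituted allyl group and turned into prenyl only after the bromination. Stille coupling of 6 with allyltributylstannane (Pd(PPh3)4, DMF, 90 °C) gives methyl 2-allyl-6-(1,3-dioxolan-2-yl)-3,5-bis(methoxymethoxy)benzoate F5. NaSEt demethylation gives 2-allyl-6-(1,3-dioxolan-2-yl)-3,5-bis(methoxymethoxy)benzoic acid F6. Aryne insertion with 17 under the conditions of step 10 gives the allyl-bearing hydroxy ketone F7. NBS with catalytic i-Pr2NH then gives the allyl-bearing bromophenol F8. Cross-metathesis of F8 with excess 2-methyl-2-butene (second-generation Grubbs catalyst RuCl2(H2IMes)(PCy3)(=CHPh), CH2Cl2, 40 °C) converts allyl into prenyl and gives 22.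

3. Step 12. During the acid hydrolysis the phenol freed next to the prenyl group may add across the protonated double bond (chroman formation), or the double bond may be hydrated.
   Fallback: it sets out from bromide 6, runs through the allyl series as far as the bromophenol F8 described above, and returns at 23; the acid step is done before the prenyl double bond exists. Hydrolysis of F8 with 2 M aq. HCl in THF should give the allyl analogue of the target, 2-allyl-6-(3-bromo-2-hydroxy-6-methoxy-4-methylbenzoyl)-3,5-dihydroxybenzaldehyde F9, whose terminal alkene cannot form a tertiary cation. Cross-metathesis of F9 with 2-methyl-2-butene (second-generation Grubbs catalyst RuCl2(H2IMes)(PCy3)(=CHPh), CH2Cl2, 40 °C) then gives 23 under neutral conditions.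

**Further compounds**

F1 | step 10 | [2-(1,3-dioxolan-2-yl)-3,5-bis(methoxymethoxy)-6-(3-methylbut-2-en-1-yl)phenyl]methanol | OCc1c(CC=C(C)C)c(OCOC)cc(OCOC)c1C2OCCO2
F2 | step 10 | 2-(1,3-dioxolan-2-yl)-3,5-bis(methoxymethoxy)-6-(3-methylbut-2-en-1-yl)benzaldehyde | O=Cc1c(CC=C(C)C)c(OCOC)cc(OCOC)c1C2OCCO2
F3 | step 10 | racemic 2-{[2-(1,3-dioxolan-2-yl)-3,5-bis(methoxymethoxy)-6-(3-methylbut-2-en-1-yl)phenyl](hydroxy)methyl}-3-methoxy-5-methylphenyl N-isopropylcarbamate | COc1cc(C)cc(OC(=O)NC(C)C)c1C(O)c1c(C2OCCO2)c(OCOC)cc(OCOC)c1CC=C(C)C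
F4 | step 10 | 2-[2-(1,3-dioxolan-2-yl)-3,5-bis(methoxymethoxy)-6-(3-methylbut-2-en-1-yl)benzoyl]-3-methoxy-5-methylphenyl N-isopropylcarbamate | COc1cc(C)cc(OC(=O)NC(C)C)c1C(=O)c1c(C2OCCO2)c(OCOC)cc(OCOC)c1CC=C(C)C
F5 | step 11 | methyl 2-allyl-6-(1,3-dioxolan-2-yl)-3,5-bis(methoxymethoxy)benzoate | COC(=O)c1c(CC=C)c(OCOC)cc(OCOC)c1C2OCCO2
F6 | step 11 | 2-allyl-6-(1,3-dioxolan-2-yl)-3,5-bis(methoxymethoxy)benzoic acid | OC(=O)c1c(CC=C)c(OCOC)cc(OCOC)c1C2OCCO2
F7 | step 11 | (2-hydroxy-6-methoxy-4-methylphenyl)[2-allyl-6-(1,3-dioxolan-2-yl)-3,5-bis(methoxymethoxy)phenyl]methanone | COc1cc(C)cc(O)c1C(=O)c1c(C2OCCO2)c(OCOC)cc(OCOC)c1CC=C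
F8 | step 11 | (3-bromo-2-hydroxy-6-methoxy-4-methylphenyl)[2-allyl-6-(1,3-dioxolan-2-yl)-3,5-bis(methoxymethoxy)phenyl]methanone | COc1cc(C)c(Br)c(O)c1C(=O)c1c(C2OCCO2)c(OCOC)cc(OCOC)c1CC=C
F9 | step 12 | 2-allyl-6-(3-bromo-2-hydroxy-6-methoxy-4-methylbenzoyl)-3,5-dihydroxybenzaldehyde | COc1cc(C)c(Br)c(O)c1C(=O)c1c(C=O)c(O)cc(O)c1CC=C
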